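## Retrosynthetic overview
1. The strategy rests on the three Ar–Cα(OH)–Cβ(OAr′)–CγH2OH arms. Cα and Cβ are vicinally oxygenated, a pairing that carbonyl polarity alone cannot join. Each Cβ is linked through its oxygen to C4 of an aromatic ring: the two syringyl rings at C7/C7′ of the 3,7-dioxabicyclo[3.3.0]octane core, and the guaiacyl ring of one inner arm.
2. Every Cα–Cβ bond is cut to O-benzylvanillin and an (E)-γ-aryloxyallyl pinacolboronate, in which Cβ is the nucleophilic γ-carbon. The vinyl group left behind is the masked CγH2OH (oxidative cleavage, then reduction).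
3. The two inner arms (αS,βR) are set together on the C2-symmetric core bis-boronate with (R)-TRIP. The outer arm (αR,βS) is set by the same sequence on one freed guaiacyl phenol with (S)-TRIP.
4. Each boronate comes from its phenol by propargylation (a primary halide), hydroboration and iridium-catalysed olefin migration.
5. Ring order: both tetrahydrofuran rings of the core are closed first and together (oxidative 8–8′ dimerisation of sinapyl alcohol, then resolution). No ring is formed afterwards.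

Key step: step 8

Nomenclature: core atoms are C7–C9 and C7′–C9′. Arms A and A′ sit on the two syringyl oxygens, and arm B sits on the guaiacyl oxygen of arm A. α, β and γ are the benzylic, ether-bearing and terminal carbons of an arm. TBS = tert-butyldimethylsilyl; Bpin = 4,4,5,5-tetramethyl-1,3,2-dioxaborolan-2-yl; TRIP = 3,3′-bis(2,4,6-triisopropylphenyl)-1,1′-binaphthyl-2,2′-diyl hydrogen phosphate.

Assumption: (R)-TRIP is taken to send the allyl unit to the Re face of an aryl aldehyde, as it does with allyl and (E)-crotyl pinacolboronate. Re attack corresponds to αS. If the aryloxy reagent responds in the opposite sense, the two catalyst enantiomers change places between steps 8 and 17 and nothing else changes.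

## Route

Step 1
Reactants: 1 syringaldehyde; 2 ethyl hydrogen malonate
Product: 3 ethyl (E)-sinapate
Conditions: pyridine, piperidine (cat.), 60 °C
Reagents that add atoms: ethyl hydrogen malonate (2), CCOC(=O)CC(=O)O
Why: Knoevenagel–Doebner condensation; decarboxylative elimination from the adduct should give only the E-cinnamate, and the free phenol needs no protection.

Step 2
Reactants: 3 ethyl (E)-sinapate
Product: 4 (E)-sinapyl alcohol
Conditions: i-Bu2AlH (4.5 equiv), toluene, 0 °C; then EtOH, H2O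
Reagents that add atoms: none
Why: 1,2-Reduction of an α,β-unsaturated ester by an electrophilic aluminium hydride; the phenol is only deprotonated (one extra equivalent) and the E-alkene is untouched.

Step 3
Reactants: 4 (E)-sinapyl alcohol (two molecules)
Product: 6 (±)-syringaresinol, via bis-quinone methide 5 (not isolated)
Conditions: FeCl3·6H2O (1.1 equiv), acetone–H2O, rt
Reagents that add atoms: none
Why: Biomimetic one-electron phenol oxidation with radical dimerisation; with C3 and C5 blocked by methoxy groups the phenoxyl radicals couple mainly C8–C8′, and each γ-OH then adds to the opposite quinone methide (5-exo-trig 1,6-addition), closing both tetrahydrofuran rings cis-fused with both aryl groups exo, as a racemate.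

Step 4
Reactants: 6 (±)-syringaresinol
Product: 7 (−)-syringaresinol, the (7R,7′R,8S,8′S) enantiomer
Conditions: preparative HPLC, cellulose tris(3,5-dimethylphenylcarbamate) on silica, hexane–EtOH, rt
Reagents that add atoms: none
Why: Chromatographic resolution on a polysaccharide carbamate phase, a separation type established for furofuran lignan enantiomers; it fixes the absolute configuration of C7, C7′, C8 and C8′, and the levorotatory antipode is the one collected.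

Step 5
Reactants: 7 (−)-syringaresinol; 8 propargyl bromide
Product: 9 (−)-syringaresinol 4,4′-di-O-propargyl ether
Conditions: 8 (3 equiv), K2CO3, DMF, 50 °C
Reagents that add atoms: propargyl bromide (8), BrCC#C
Why: Williamson ether synthesis; the hindered 2,6-dimethoxyphenoxide meets an unhindered primary propargylic halide, so the congested aryl ether is made at a CH2 group and not at a secondary carbon.

Step 6
Reactants: 9 di-O-propargyl ether; 10 pinacolborane
Product: 11 (−)-syringaresinol 4,4′-bis-O-[(E)-3-(Bpin)prop-2-en-1-yl] ether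
Conditions: 10 (2.5 equiv), Cp2Zr(H)Cl (10 mol %), Et3N (10 mol %), THF, 60 °C
Reagents that add atoms: pinacolborane (10), CC1(C)OBOC1(C)C
Why: Cp2Zr(H)Cl-catalysed alkyne hydroboration (hydrozirconation, then Zr-to-B exchange); syn addition with boron at the terminal carbon gives the (E)-alkenylboronates, and all ethers are inert.

Step 7
Reactants: 11 bis-(E)-alkenylboronate
Product: 12 (−)-syringaresinol 4,4′-bis-O-[(E)-3-(Bpin)prop-1-en-1-yl] ether (bis-(E)-γ-aryloxyallylboronate)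
Conditions: [Ir(cod)(PPh2Me)2]PF6 (5 mol %), activated with H2 then purged with Ar, THF, rt; filtration through neutral alumina
Reagents that add atoms: none
Why: Olefin transposition by a cationic iridium hydride (reversible insertion/β-hydride elimination), the reaction type that turns 3-silyloxy- and 3-alkoxyprop-1-enylboronates into (E)-γ-oxyallylboronates and allyl aryl ethers into (E)-propenyl aryl ethers; the enol ether is the thermodynamic sink because the aryl ring, twisted by its two ortho methoxy groups, leaves the oxygen lone pair to the alkene.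

Step 8
Reactants: 12 bis-(E)-γ-aryloxyallylboronate; 13 O-benzylvanillin (two molecules)
Product: 15 (−)-syringaresinol 4,4′-bis-O-[(1S,2R)-1-(4-benzyloxy-3-methoxyphenyl)-1-hydroxybut-3-en-2-yl] ether, via bis-borate 14 (not isolated)
Conditions: 13 (2.6 equiv), (R)-TRIP (10 mol %), 4 Å MS, toluene, −30 → 0 °C; then aq. NaHCO3
Reagents that add atoms: O-benzylvanillin (13), COc1cc(C=O)ccc1OCc1ccccc1
Why: Proposed new method: each (E)-γ-aryloxyallyl pinacolboronate terminus binds one aldehyde at boron and transfers its oxygen-bearing γ-carbon through a closed six-membered chair transition state, while the phosphoric acid O–H hydrogen-bonds to the pseudo-axial dioxaborolane oxygen (raising the Lewis acidity of boron) and its P=O contacts the formyl C–H. The closest known reaction types are the anti-selective additions of (E)-γ-alkoxy- and γ-silyloxyallylboronates to aldehydes and the BINOL-phosphoric-acid-catalysed additions of allyl, crotyl and γ-alkoxyallyl pinacolboronates to aryl aldehydes; the new elements are the O-aryl group on the γ-carbon and the twofold use on one substrate. Two C–C bonds (Cα–Cβ of arms A and A′) are formed and no ring is closed. The relative configuration (anti, which is erythro) follows from the E double bond, which puts OAr and the aldehyde aryl group both equatorial in the chair, and the absolute configuration (αS,βR in both arms) follows from Re-face selection by (R)-TRIP, the nearest core stereocentre lying six bonds from the reacting carbon. The step needs γ-attack (enforced by the cyclic SE2′ geometry), survival of the enol ether boronate towards acid (an aryl enol ether is less basic than an alkyl one; only a catalytic weak acid is present, at low temperature over sieves), a negligible uncatalysed background (pinacol ester plus an electron-rich aldehyde at −30 °C) and complete reaction at both ends (excess aldehyde). Because the two ends react independently on a chiral core, a wrong-face event gives a diastereomer that chromatography can remove, not the enantiomer.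

Step 9
Reactants: 15 bis-homoallylic alcohol
Product: 16 bis-α-O-TBS ether of 15
Conditions: TBSOTf (3 equiv), 2,6-lutidine, CH2Cl2, 0 °C
Reagents that add atoms: TBSOTf, CC(C)(C)[Si](C)(C)OS(=O)(=O)C(F)(F)F
Why: Silyl triflate silylation of a hindered secondary alcohol; capping Cα–OH shuts off the retro-aldol path that a free β-hydroxy-α-aryloxy aldehyde would have in the next step.

Step 10
Reactants: 16 bis-α-O-TBS ether
Product: 18 bis-γ-alcohol (each vinyl replaced by CH2OH; αS,βR in both arms), via dialdehyde 17 (not isolated)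
Conditions: OsO4 (2 mol %), NaIO4 (8 equiv), 2,6-lutidine, dioxane–H2O, rt; extractive work-up; NaBH4, THF–MeOH, −20 → 0 °C
Reagents that add atoms: OsO4, O=[Os](=O)(=O)=O, reoxidised by NaIO4, [Na+].[O-]I(=O)(=O)=O (source of the new Cγ oxygen)
Why: Johnson–Lemieux cleavage followed by borohydride reduction; only the monosubstituted alkenes react because every phenol is still benzylated, and immediate cold reduction of the crude α-aryloxy aldehyde guards Cβ against epimerisation.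

Step 11
Reactants: 18 bis-γ-alcohol
Product: 19 tetra-TBS ether (α- and γ-OTBS in arms A and A′, both guaiacyl phenols benzylated)
Conditions: TBSCl (3 equiv), imidazole, DMF, rt
Reagents that add atoms: TBSCl, CC(C)(C)[Si](C)(C)Cl
Why: Standard silylation of unhindered primary alcohols, which leaves no protic group to interfere with the borane, the iridium catalyst or the phosphoric acid in the second round.

Step 12
Reactants: 19 tetra-TBS ether
Product: 20 C2-symmetric bis-phenol (both benzyl groups removed)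
Conditions: H2 (1 atm), Pd/C (10 wt % Pd), EtOAc, rt
Reagents that add atoms: none
Why: Hydrogenolysis of aryl benzyl ethers under neutral conditions; these cleave well before benzylic silyl ethers or the furofuran C7–O bonds, and no alkene remains to be reduced.

Step 13
Reactants: 20 bis-phenol; 8 propargyl bromide
Product: 21 mono-O-propargyl ether mono-phenol
Conditions: 8 (0.9 equiv, slow addition), K2CO3, DMF, rt; recovered 20 is resubmitted
Reagents that add atoms: propargyl bromide (8), BrCC#C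
Why: Williamson alkylation with the electrophile limiting; the two phenols are homotopic, so mono-alkylation gives one compound, and the statistical mixture of bis-phenol, mono-phenol and bis-ether differs enough in polarity to be separated.

Step 14
Reactants: 21 mono-propargyl ether mono-phenol
Product: 22 propargyl/benzyl bis-ether
Conditions: BnBr, K2CO3, DMF, rt
Reagents that add atoms: benzyl bromide, BrCc1ccccc1
Why: Williamson benzylation; it removes the last acidic proton and keeps this phenol masked until the final neutral hydrogenolysis, so no phenoxide para to a benzylic C–O bond is exposed to fluoride.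

Step 15
Reactants: 22 propargyl/benzyl bis-ether; 10 pinacolborane
Product: 23 (E)-3-aryloxyprop-1-enylboronate of arm A
Conditions: 10 (1.3 equiv), Cp2Zr(H)Cl (10 mol %), Et3N (10 mol %), THF, 60 °C
Reagents that add atoms: pinacolborane (10), CC1(C)OBOC1(C)C
Why: Cp2Zr(H)Cl-catalysed alkyne hydroboration as in step 6; syn, terminal-selective addition gives the E-alkenylboronate, and silyl and benzyl ethers are inert.

Step 16
Reactants: 23 (E)-alkenylboronate
Product: 24 (E)-γ-(guaiacyloxy)allyl pinacolboronate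
Conditions: [Ir(cod)(PPh2Me)2]PF6 (5 mol %), activated with H2 then purged with Ar, THF, rt; filtration through neutral alumina
Reagents that add atoms: none
Why: The same cationic iridium hydride olefin transposition as in step 7; there is no other alkene in the molecule, and benzyl ethers survive because hydrogen is removed after activation.

Step 17
Reactants: 24 (E)-γ-aryloxyallylboronate; 13 O-benzylvanillin
Product: 26 arm-B homoallylic alcohol with (1R,2S)-1-aryl-2-aryloxybut-3-en-1-ol unit, via borate 25 (not isolated)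
Conditions: 13 (1.5 equiv), (S)-TRIP (10 mol %), 4 Å MS, toluene, −30 → 0 °C; then aq. NaHCO3
Reagents that add atoms: O-benzylvanillin (13), COc1cc(C=O)ccc1OCc1ccccc1
Why: Proposed new method: this is the same phosphoric-acid-activated closed-chair γ-aryloxyallylboration as in step 8 (closest known types: anti-selective (E)-γ-alkoxy/silyloxyallylboration and chiral phosphoric acid catalysed allyl-, crotyl- and γ-alkoxyallylboration of aryl aldehydes); the E-alkene sets anti (erythro), the enantiomeric catalyst selects the Si face to give αR,βS, and the existing stereocentres lie para across the guaiacyl ring, too far away to oppose the catalyst.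

Step 18
Reactants: 26 arm-B homoallylic alcohol
Product: 27 penta-TBS ether
Conditions: TBSOTf, 2,6-lutidine, CH2Cl2, 0 °C
Reagents that add atoms: TBSOTf, CC(C)(C)[Si](C)(C)OS(=O)(=O)C(F)(F)F
Why: Silyl triflate silylation of the secondary benzylic alcohol, again to block retro-aldol cleavage at the aldehyde stage.

Step 19
Reactants: 27 penta-TBS ether
Product: 29 arm-B γ-alcohol (αR,βS), via aldehyde 28 (not isolated)
Conditions: OsO4 (2 mol %), NaIO4 (4 equiv), 2,6-lutidine, dioxane–H2O, rt; extractive work-up; NaBH4, THF–MeOH, −20 → 0 °C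
Reagents that add atoms: OsO4, O=[Os](=O)(=O)=O, reoxidised by NaIO4, [Na+].[O-]I(=O)(=O)=O (source of the new Cγ oxygen)
Why: Johnson–Lemieux cleavage and borohydride reduction as in step 10; the vinyl group is the only oxidisable site, since both phenols are benzylated.

Step 20
Reactants: 29 arm-B γ-alcohol
Product: 30 hexaol di-O-benzyl ether (all five TBS groups removed)
Conditions: Bu4NF (8 equiv), AcOH (8 equiv), THF, rt → 40 °C
Reagents that add atoms: none
Why: Fluoride desilylation buffered with acetic acid; with both terminal phenols still benzylated no p-quinone methide can form, so the three benzylic carbinol centres keep their configuration.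

Step 21
Reactants: 30 hexaol di-O-benzyl ether
Product: 31 target CNP0316493.2
Conditions: H2 (1 atm), Pd/C (10 wt % Pd), EtOAc–EtOH, rt, stopped at full conversion
Reagents that add atoms: none
Why: Neutral hydrogenolysis of the two aryl benzyl ethers as the last step; aryl benzyl ethers cleave faster than secondary benzylic alcohols and the furofuran C–O bonds, and neither acid nor base touches the labile p-hydroxybenzyl alcohol units.

## Compound list
1 | syringaldehyde | COc1cc(C=O)cc(OC)c1O | starting material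
2 | ethyl hydrogen malonate | CCOC(=O)CC(=O)O | starting material
3 | ethyl (E)-sinapate | CCOC(=O)/C=C/c1cc(OC)c(O)c(OC)c1 | intermediate
4 | (E)-sinapyl alcohol | OC/C=C/c1cc(OC)c(O)c(OC)c1 | intermediate
5 | racemic 8,8′-coupled bis-quinone methide (both enantiomers written) | OC[C@@H](C=C1C=C(OC)C(=O)C(OC)=C1)[C@H](C=C1C=C(OC)C(=O)C(OC)=C1)CO.OC[C@H](C=C1C=C(OC)C(=O)C(OC)=C1)[C@@H](C=C1C=C(OC)C(=O)C(OC)=C1)CO | intermediate (not isolated)
6 | (±)-syringaresinol (both enantiomers written) | COc1cc([C@@H]2OC[C@@H]3[C@H]2CO[C@H]3c2cc(OC)c(O)c(OC)c2)cc(OC)c1O.COc1cc([C@H]2OC[C@H]3[C@@H]2CO[C@@H]3c2cc(OC)c(O)c(OC)c2)cc(OC)c1O | intermediate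
7 | (−)-syringaresinol, (7R,7′R,8S,8′S) | COc1cc([C@@H]2OC[C@@H]3[C@H]2CO[C@H]3c2cc(OC)c(O)c(OC)c2)cc(OC)c1O | intermediate
8 | propargyl bromide | BrCC#C | starting material
9 | (−)-syringaresinol 4,4′-di-O-propargyl ether | C#CCOc1c(OC)cc([C@@H]2OC[C@@H]3[C@H]2CO[C@H]3c2cc(OC)c(OCC#C)c(OC)c2)cc1OC | intermediate
10 | pinacolborane | CC1(C)OBOC1(C)C | starting material
11 | core bis[(E)-3-(Bpin)prop-2-enyl] ether | CC1(C)OB(/C=C/COc2c(OC)cc([C@@H]3OC[C@@H]4[C@H]3CO[C@H]4c3cc(OC)c(OC/C=C/B4OC(C)(C)C(C)(C)O4)c(OC)c3)cc2OC)OC1(C)C | intermediate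
12 | core bis[(E)-3-(Bpin)prop-1-enyl] ether (key-step precursor) | CC1(C)OB(C/C=C/Oc2c(OC)cc([C@@H]3OC[C@@H]4[C@H]3CO[C@H]4c3cc(OC)c(O/C=C/CB4OC(C)(C)C(C)(C)O4)c(OC)c3)cc2OC)OC1(C)C | intermediate
13 | O-benzylvanillin | COc1cc(C=O)ccc1OCc1ccccc1 | starting material
14 | bis-α-O-Bpin borate of 15 | COc1cc([C@H](OB2OC(C)(C)C(C)(C)O2)[C@@H](C=C)Oc3c(OC)cc([C@@H]4OC[C@@H]5[C@H]4CO[C@H]5c4cc(OC)c(O[C@H](C=C)[C@@H](OB5OC(C)(C)C(C)(C)O5)c5ccc(OCc6ccccc6)c(OC)c5)c(OC)c4)cc3OC)ccc1OCc2ccccc2 | intermediate (not isolated)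
15 | C2-symmetric core bis[(1S,2R)-1-(4-benzyloxy-3-methoxyphenyl)-1-hydroxybut-3-en-2-yl] ether (key-step product) | COc1cc([C@H](O)[C@@H](C=C)Oc3c(OC)cc([C@@H]4OC[C@@H]5[C@H]4CO[C@H]5c4cc(OC)c(O[C@H](C=C)[C@@H](O)c5ccc(OCc6ccccc6)c(OC)c5)c(OC)c4)cc3OC)ccc1OCc2ccccc2 | intermediate
16 | bis-α-O-TBS ether of 15 | COc1cc([C@H](O[Si](C)(C)C(C)(C)C)[C@@H](C=C)Oc3c(OC)cc([C@@H]4OC[C@@H]5[C@H]4CO[C@H]5c4cc(OC)c(O[C@H](C=C)[C@@H](O[Si](C)(C)C(C)(C)C)c5ccc(OCc6ccccc6)c(OC)c5)c(OC)c4)cc3OC)ccc1OCc2ccccc2 | intermediate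
17 | dialdehyde (spatial arrangement of 16; formally 2S,3S in each propanal unit because CHO outranks Cα) | COc1cc([C@H](O[Si](C)(C)C(C)(C)C)[C@@H](C=O)Oc3c(OC)cc([C@@H]4OC[C@@H]5[C@H]4CO[C@H]5c4cc(OC)c(O[C@H](C=O)[C@@H](O[Si](C)(C)C(C)(C)C)c5ccc(OCc6ccccc6)c(OC)c5)c(OC)c4)cc3OC)ccc1OCc2ccccc2 | intermediate (not isolated)
18 | bis-γ-alcohol, α-OTBS, (αS,βR) in arms A and A′ | COc1cc([C@H](O[Si](C)(C)C(C)(C)C)[C@@H](CO)Oc3c(OC)cc([C@@H]4OC[C@@H]5[C@H]4CO[C@H]5c4cc(OC)c(O[C@H](CO)[C@@H](O[Si](C)(C)C(C)(C)C)c5ccc(OCc6ccccc6)c(OC)c5)c(OC)c4)cc3OC)ccc1OCc2ccccc2 | intermediate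
19 | tetra-TBS ether, di-O-benzyl | COc1cc([C@H](O[Si](C)(C)C(C)(C)C)[C@@H](CO[Si](C)(C)C(C)(C)C)Oc3c(OC)cc([C@@H]4OC[C@@H]5[C@H]4CO[C@H]5c4cc(OC)c(O[C@H](CO[Si](C)(C)C(C)(C)C)[C@@H](O[Si](C)(C)C(C)(C)C)c5ccc(OCc6ccccc6)c(OC)c5)c(OC)c4)cc3OC)ccc1OCc2ccccc2 | intermediate
20 | tetra-TBS bis-phenol | COc1cc([C@H](O[Si](C)(C)C(C)(C)C)[C@@H](CO[Si](C)(C)C(C)(C)C)Oc3c(OC)cc([C@@H]4OC[C@@H]5[C@H]4CO[C@H]5c4cc(OC)c(O[C@H](CO[Si](C)(C)C(C)(C)C)[C@@H](O[Si](C)(C)C(C)(C)C)c5ccc(O)c(OC)c5)c(OC)c4)cc3OC)ccc1O | intermediate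
21 | mono-O-propargyl ether (arm A), free phenol on arm A′ | C#CCOc2ccc([C@H](O[Si](C)(C)C(C)(C)C)[C@@H](CO[Si](C)(C)C(C)(C)C)Oc3c(OC)cc([C@@H]4OC[C@@H]5[C@H]4CO[C@H]5c4cc(OC)c(O[C@H](CO[Si](C)(C)C(C)(C)C)[C@@H](O[Si](C)(C)C(C)(C)C)c5ccc(O)c(OC)c5)c(OC)c4)cc3OC)cc2OC | intermediate
22 | O-propargyl (arm A) / O-benzyl (arm A′) bis-ether | C#CCOc2ccc([C@H](O[Si](C)(C)C(C)(C)C)[C@@H](CO[Si](C)(C)C(C)(C)C)Oc3c(OC)cc([C@@H]4OC[C@@H]5[C@H]4CO[C@H]5c4cc(OC)c(O[C@H](CO[Si](C)(C)C(C)(C)C)[C@@H](O[Si](C)(C)C(C)(C)C)c5ccc(OCc6ccccc6)c(OC)c5)c(OC)c4)cc3OC)cc2OC | intermediate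
23 | arm-A O-[(E)-3-(Bpin)prop-2-enyl] ether | CC1(C)OB(/C=C/COc2ccc([C@H](O[Si](C)(C)C(C)(C)C)[C@@H](CO[Si](C)(C)C(C)(C)C)Oc3c(OC)cc([C@@H]4OC[C@@H]5[C@H]4CO[C@H]5c4cc(OC)c(O[C@H](CO[Si](C)(C)C(C)(C)C)[C@@H](O[Si](C)(C)C(C)(C)C)c5ccc(OCc6ccccc6)c(OC)c5)c(OC)c4)cc3OC)cc2OC)OC1(C)C | intermediate
24 | arm-A O-[(E)-3-(Bpin)prop-1-enyl] ether | CC1(C)OB(C/C=C/Oc2ccc([C@H](O[Si](C)(C)C(C)(C)C)[C@@H](CO[Si](C)(C)C(C)(C)C)Oc3c(OC)cc([C@@H]4OC[C@@H]5[C@H]4CO[C@H]5c4cc(OC)c(O[C@H](CO[Si](C)(C)C(C)(C)C)[C@@H](O[Si](C)(C)C(C)(C)C)c5ccc(OCc6ccccc6)c(OC)c5)c(OC)c4)cc3OC)cc2OC)OC1(C)C | intermediate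
25 | α-O-Bpin borate of 26 | COc1cc([C@@H](OB7OC(C)(C)C(C)(C)O7)[C@H](C=C)Oc2ccc([C@H](O[Si](C)(C)C(C)(C)C)[C@@H](CO[Si](C)(C)C(C)(C)C)Oc3c(OC)cc([C@@H]4OC[C@@H]5[C@H]4CO[C@H]5c4cc(OC)c(O[C@H](CO[Si](C)(C)C(C)(C)C)[C@@H](O[Si](C)(C)C(C)(C)C)c5ccc(OCc6ccccc6)c(OC)c5)c(OC)c4)cc3OC)cc2OC)ccc1OCc7ccccc7 | intermediate (not isolated)
26 | arm-B homoallylic alcohol, (1R,2S) anti | COc1cc([C@@H](O)[C@H](C=C)Oc2ccc([C@H](O[Si](C)(C)C(C)(C)C)[C@@H](CO[Si](C)(C)C(C)(C)C)Oc3c(OC)cc([C@@H]4OC[C@@H]5[C@H]4CO[C@H]5c4cc(OC)c(O[C@H](CO[Si](C)(C)C(C)(C)C)[C@@H](O[Si](C)(C)C(C)(C)C)c5ccc(OCc6ccccc6)c(OC)c5)c(OC)c4)cc3OC)cc2OC)ccc1OCc7ccccc7 | intermediate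
27 | penta-TBS ether (arm-B α-OTBS, vinyl) | COc1cc([C@@H](O[Si](C)(C)C(C)(C)C)[C@H](C=C)Oc2ccc([C@H](O[Si](C)(C)C(C)(C)C)[C@@H](CO[Si](C)(C)C(C)(C)C)Oc3c(OC)cc([C@@H]4OC[C@@H]5[C@H]4CO[C@H]5c4cc(OC)c(O[C@H](CO[Si](C)(C)C(C)(C)C)[C@@H](O[Si](C)(C)C(C)(C)C)c5ccc(OCc6ccccc6)c(OC)c5)c(OC)c4)cc3OC)cc2OC)ccc1OCc7ccccc7 | intermediate
28 | arm-B aldehyde (spatial arrangement of 27; formally 2R,3R) | COc1cc([C@@H](O[Si](C)(C)C(C)(C)C)[C@H](C=O)Oc2ccc([C@H](O[Si](C)(C)C(C)(C)C)[C@@H](CO[Si](C)(C)C(C)(C)C)Oc3c(OC)cc([C@@H]4OC[C@@H]5[C@H]4CO[C@H]5c4cc(OC)c(O[C@H](CO[Si](C)(C)C(C)(C)C)[C@@H](O[Si](C)(C)C(C)(C)C)c5ccc(OCc6ccccc6)c(OC)c5)c(OC)c4)cc3OC)cc2OC)ccc1OCc7ccccc7 | intermediate (not isolated)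
29 | arm-B γ-alcohol, penta-TBS, di-O-benzyl | COc1cc([C@@H](O[Si](C)(C)C(C)(C)C)[C@H](CO)Oc2ccc([C@H](O[Si](C)(C)C(C)(C)C)[C@@H](CO[Si](C)(C)C(C)(C)C)Oc3c(OC)cc([C@@H]4OC[C@@H]5[C@H]4CO[C@H]5c4cc(OC)c(O[C@H](CO[Si](C)(C)C(C)(C)C)[C@@H](O[Si](C)(C)C(C)(C)C)c5ccc(OCc6ccccc6)c(OC)c5)c(OC)c4)cc3OC)cc2OC)ccc1OCc7ccccc7 | intermediate
30 | hexaol di-O-benzyl ether | COc1cc([C@@H](O)[C@H](CO)Oc2ccc([C@H](O)[C@@H](CO)Oc3c(OC)cc([C@@H]4OC[C@@H]5[C@H]4CO[C@H]5c4cc(OC)c(O[C@H](CO)[C@@H](O)c5ccc(OCc6ccccc6)c(OC)c5)c(OC)c4)cc3OC)cc2OC)ccc1OCc7ccccc7 | intermediate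
31 | CNP0316493.2: core 7R,7′R,8S,8′S; arms A and A′ αS,βR; arm B αR,βS | COc1cc([C@@H](O)[C@H](CO)Oc2ccc([C@H](O)[C@@H](CO)Oc3c(OC)cc([C@@H]4OC[C@@H]5[C@H]4CO[C@H]5c4cc(OC)c(O[C@H](CO)[C@@H](O)c5ccc(O)c(OC)c5)c(OC)c4)cc3OC)cc2OC)ccc1O | target

## Step count
Total step count: 21. Longest linear sequence: 21 steps, from syringaldehyde. All other building blocks are purchased.

## The three steps most likely to fail

**1. Step 8 (labelled).**
- What may go wrong: the acid catalyst may protonate the enol ether boronate, or cause protodeboronation, faster than the slow addition to an electron-rich aldehyde. The second terminus may react incompletely. The bulky γ-aryloxy group may disturb facial selection in the catalyst pocket.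
- Fallback: an Evans syn-aldol reaction followed by Mitsunobu inversion at Cα. It sets out from 7 and comes back at 19.
- Both phenols of 7 are alkylated (K2CO3, MeCN, rt) with (S)-4-benzyl-3-(bromoacetyl)oxazolidin-2-one F1, itself made from (S)-4-benzyloxazolidin-2-one, n-BuLi and bromoacetyl bromide. This gives the core bis(aryloxyacetyl)imide F2.
- Enolisation with Bu2BOTf/i-Pr2NEt and addition of 13 should give the bis-syn-aldol adduct F3, with Cβ correct and Cα epimeric.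
- NaBH4 in THF–H2O removes both auxiliaries to give the threo bis-1,3-diol F4.
- TBSCl/imidazole silylates only the primary hydroxyls to give the threo bis-γ-silyl ether F5.
- 4-Nitrobenzoic acid, PPh3 and DIAD invert both Cα centres to give the erythro bis-4-nitrobenzoate F6.
- K2CO3/MeOH frees the erythro bis-α-alcohol F7, and TBSOTf/2,6-lutidine converts it into 19.

**2. Step 17 (labelled).**
- What may go wrong: the same acid-induced loss of the boronate, now in a crowded, heavily silylated substrate that reacts more slowly, or weaker facial selection with the less hindered guaiacyl ether.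
- Fallback: the same aldol/inversion logic with the enantiomeric auxiliary. It sets out from 20 and comes back at 30.
- Limiting (R)-4-benzyl-3-(bromoacetyl)oxazolidin-2-one F8 (prepared like its antipode) mono-alkylates 20 to give the mono-imide mono-phenol F9.
- BnBr/K2CO3 gives the benzylated mono-imide F10.
- The Bu2BOTf-mediated Evans syn-aldol reaction with 13 gives the arm-B syn-aldol adduct F11.
- NaBH4 gives the arm-B threo diol F12, and TBSCl gives the arm-B threo γ-silyl ether F13.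
- Mitsunobu inversion gives the arm-B erythro 4-nitrobenzoate F14, and K2CO3/MeOH gives the arm-B erythro α-alcohol F15.
- Bu4NF/AcOH removes all five silyl groups to reach 30.

**3. Step 7.**
- What may go wrong: migration may be incomplete at one of the two termini. Partial formation of the Z-enol ether would be carried into threo product. Residual hydrogen may saturate an alkene.
- Fallback: the E-allylboronate is built by one-carbon homologation instead of isomerisation. It sets out from 7 and comes back at 12.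
- KH and trichloroethylene in THF give the core bis[(E)-1,2-dichlorovinyl] ether F16.
- Excess n-BuLi (−78 → −40 °C), then MeOH, gives the core bis(ethynyl) ether F17.
- Pinacolborane 10 with catalytic Cp2Zr(H)Cl gives the core bis[(E)-2-(Bpin)vinyl] ether F18.
- Matteson homologation with LiCH2Cl (ICH2Cl, n-BuLi, THF, −78 °C → rt) inserts CH2 into each B–C bond with retention of the E geometry, giving 12.

## Further compounds
F1 | step 8 | (S)-4-benzyl-3-(bromoacetyl)oxazolidin-2-one | O=C(CBr)N1[C@@H](Cc2ccccc2)COC1=O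
F2 | step 8 | core bis(aryloxyacetyl)imide of (S)-4-benzyloxazolidin-2-one | O=C(COc1c(OC)cc([C@@H]2OC[C@@H]3[C@H]2CO[C@H]3c2cc(OC)c(OCC(=O)N3[C@@H](Cc4ccccc4)COC3=O)c(OC)c2)cc1OC)N1[C@@H](Cc2ccccc2)COC1=O
F3 | step 8 | bis-syn-aldol adduct | COc1cc([C@@H](O)[C@@H](C(=O)N2[C@@H](Cc7ccccc7)COC2=O)Oc3c(OC)cc([C@@H]4OC[C@@H]5[C@H]4CO[C@H]5c4cc(OC)c(O[C@H](C(=O)N5[C@@H](Cc6ccccc6)COC5=O)[C@H](O)c5ccc(OCc6ccccc6)c(OC)c5)c(OC)c4)cc3OC)ccc1OCc2ccccc2
F4 | step 8 | threo bis-1,3-diol (αR,βR) | COc1cc([C@@H](O)[C@@H](CO)Oc3c(OC)cc([C@@H]4OC[C@@H]5[C@H]4CO[C@H]5c4cc(OC)c(O[C@H](CO)[C@H](O)c5ccc(OCc6ccccc6)c(OC)c5)c(OC)c4)cc3OC)ccc1OCc2ccccc2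
F5 | step 8 | threo bis-γ-silyl ether | COc1cc([C@@H](O)[C@@H](CO[Si](C)(C)C(C)(C)C)Oc3c(OC)cc([C@@H]4OC[C@@H]5[C@H]4CO[C@H]5c4cc(OC)c(O[C@H](CO[Si](C)(C)C(C)(C)C)[C@H](O)c5ccc(OCc6ccccc6)c(OC)c5)c(OC)c4)cc3OC)ccc1OCc2ccccc2
F6 | step 8 | erythro bis-4-nitrobenzoate | COc1cc([C@H](OC(=O)c2ccc(cc2)[N+](=O)[O-])[C@@H](CO[Si](C)(C)C(C)(C)C)Oc3c(OC)cc([C@@H]4OC[C@@H]5[C@H]4CO[C@H]5c4cc(OC)c(O[C@H](CO[Si](C)(C)C(C)(C)C)[C@@H](OC(=O)c5ccc(cc5)[N+](=O)[O-])c5ccc(OCc6ccccc6)c(OC)c5)c(OC)c4)cc3OC)ccc1OCc2ccccc2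
F7 | step 8 | erythro bis-α-alcohol, γ-OTBS | COc1cc([C@H](O)[C@@H](CO[Si](C)(C)C(C)(C)C)Oc3c(OC)cc([C@@H]4OC[C@@H]5[C@H]4CO[C@H]5c4cc(OC)c(O[C@H](CO[Si](C)(C)C(C)(C)C)[C@@H](O)c5ccc(OCc6ccccc6)c(OC)c5)c(OC)c4)cc3OC)ccc1OCc2ccccc2
F8 | step 17 | (R)-4-benzyl-3-(bromoacetyl)oxazolidin-2-one | O=C(CBr)N1[C@H](Cc2ccccc2)COC1=O
F9 | step 17 | mono-imide mono-phenol | O=C(COc2ccc([C@H](O[Si](C)(C)C(C)(C)C)[C@@H](CO[Si](C)(C)C(C)(C)C)Oc3c(OC)cc([C@@H]4OC[C@@H]5[C@H]4CO[C@H]5c4cc(OC)c(O[C@H](CO[Si](C)(C)C(C)(C)C)[C@@H](O[Si](C)(C)C(C)(C)C)c5ccc(O)c(OC)c5)c(OC)c4)cc3OC)cc2OC)N1[C@H](Cc7ccccc7)COC1=O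
F10 | step 17 | benzylated mono-imide | O=C(COc2ccc([C@H](O[Si](C)(C)C(C)(C)C)[C@@H](CO[Si](C)(C)C(C)(C)C)Oc3c(OC)cc([C@@H]4OC[C@@H]5[C@H]4CO[C@H]5c4cc(OC)c(O[C@H](CO[Si](C)(C)C(C)(C)C)[C@@H](O[Si](C)(C)C(C)(C)C)c5ccc(OCc6ccccc6)c(OC)c5)c(OC)c4)cc3OC)cc2OC)N1[C@H](Cc7ccccc7)COC1=O
F11 | step 17 | arm-B syn-aldol adduct | COc1cc([C@H](O)[C@H](C(=O)N7[C@H](Cc8ccccc8)COC7=O)Oc2ccc([C@H](O[Si](C)(C)C(C)(C)C)[C@@H](CO[Si](C)(C)C(C)(C)C)Oc3c(OC)cc([C@@H]4OC[C@@H]5[C@H]4CO[C@H]5c4cc(OC)c(O[C@H](CO[Si](C)(C)C(C)(C)C)[C@@H](O[Si](C)(C)C(C)(C)C)c5ccc(OCc6ccccc6)c(OC)c5)c(OC)c4)cc3OC)cc2OC)ccc1OCc7ccccc7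
F12 | step 17 | arm-B threo diol (αS,βS) | COc1cc([C@H](O)[C@H](CO)Oc2ccc([C@H](O[Si](C)(C)C(C)(C)C)[C@@H](CO[Si](C)(C)C(C)(C)C)Oc3c(OC)cc([C@@H]4OC[C@@H]5[C@H]4CO[C@H]5c4cc(OC)c(O[C@H](CO[Si](C)(C)C(C)(C)C)[C@@H](O[Si](C)(C)C(C)(C)C)c5ccc(OCc6ccccc6)c(OC)c5)c(OC)c4)cc3OC)cc2OC)ccc1OCc7ccccc7
F13 | step 17 | arm-B threo γ-silyl ether | COc1cc([C@H](O)[C@H](CO[Si](C)(C)C(C)(C)C)Oc2ccc([C@H](O[Si](C)(C)C(C)(C)C)[C@@H](CO[Si](C)(C)C(C)(C)C)Oc3c(OC)cc([C@@H]4OC[C@@H]5[C@H]4CO[C@H]5c4cc(OC)c(O[C@H](CO[Si](C)(C)C(C)(C)C)[C@@H](O[Si](C)(C)C(C)(C)C)c5ccc(OCc6ccccc6)c(OC)c5)c(OC)c4)cc3OC)cc2OC)ccc1OCc7ccccc7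
F14 | step 17 | arm-B erythro 4-nitrobenzoate | COc1cc([C@@H](OC(=O)c7ccc(cc7)[N+](=O)[O-])[C@H](CO[Si](C)(C)C(C)(C)C)Oc2ccc([C@H](O[Si](C)(C)C(C)(C)C)[C@@H](CO[Si](C)(C)C(C)(C)C)Oc3c(OC)cc([C@@H]4OC[C@@H]5[C@H]4CO[C@H]5c4cc(OC)c(O[C@H](CO[Si](C)(C)C(C)(C)C)[C@@H](O[Si](C)(C)C(C)(C)C)c5ccc(OCc6ccccc6)c(OC)c5)c(OC)c4)cc3OC)cc2OC)ccc1OCc7ccccc7
F15 | step 17 | arm-B erythro α-alcohol, γ-OTBS | COc1cc([C@@H](O)[C@H](CO[Si](C)(C)C(C)(C)C)Oc2ccc([C@H](O[Si](C)(C)C(C)(C)C)[C@@H](CO[Si](C)(C)C(C)(C)C)Oc3c(OC)cc([C@@H]4OC[C@@H]5[C@H]4CO[C@H]5c4cc(OC)c(O[C@H](CO[Si](C)(C)C(C)(C)C)[C@@H](O[Si](C)(C)C(C)(C)C)c5ccc(OCc6ccccc6)c(OC)c5)c(OC)c4)cc3OC)cc2OC)ccc1OCc7ccccc7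
F16 | step 7 | core bis[(E)-1,2-dichlorovinyl] ether | Cl/C=C(/Cl)Oc1c(OC)cc([C@@H]2OC[C@@H]3[C@H]2CO[C@H]3c2cc(OC)c(O/C(Cl)=C\Cl)c(OC)c2)cc1OC
F17 | step 7 | core bis(ethynyl) ether | C#COc1c(OC)cc([C@@H]2OC[C@@H]3[C@H]2CO[C@H]3c2cc(OC)c(OC#C)c(OC)c2)cc1OC
F18 | step 7 | core bis[(E)-2-(Bpin)vinyl] ether | CC1(C)OB(/C=C/Oc2c(OC)cc([C@@H]3OC[C@@H]4[C@H]3CO[C@H]4c3cc(OC)c(O/C=C/B4OC(C)(C)C(C)(C)O4)c(OC)c3)cc2OC)OC1(C)C
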